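**Plan**

1. Numbering: C1 = quaternary ring-fusion carbon with the methyl, C2–C3 = CH2, C4 = isopropyl carbinol, C5 = ring-fusion CH, C6 = anisoyloxy carbon, C7, C8(Me)=C9, C10 = acetoxy carbon bonded back to C1; β = face of the C1 methyl, α = the other face.
2. Enabling feature: C1 carries the C1–C10 bond of the seven-membered ring and sits 1,3 to the oxygenated C6 through C5, so C1–C10 plus a C9 carbonyl is the retron of a Claisen shift of a C6–O–C9(=C10) allyl vinyl ether.
3. Cuts, in retrosynthetic order: both ester C–O bonds; C10–O (allylic oxidation, enone reduction); C4–isopropyl (organocerium on a C4 ketone); C6–O and C5–H (hydroboration of C5=C6); C1–C10 and O–C9 (key step); C5–C6 (vinyllithium plus aldehyde); C8–C9 (conjugate alkynylation of crotonaldehyde).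
4. Forward: the five-membered ring is bought as a bromoenone, the C6–C10 chain is attached as an alkynal, and the seven-membered ring arises in step 7 (O–C9 by 5-exo-dig addition, then C1–C10 by [3,3] shift). The C9 ketone is then spent as an enol triflate that fixes C8=C9, and C10 is oxidised last.
5. Stereochemistry: C6 carbinol by CBS reduction, handed on to quaternary C1 in the Claisen shift; the C1 methyl then steers C5/C6 (hydroboration), C4 (isopropyl addition) and C10 (Luche reduction), each by α-face approach.

Key step: step 7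

Remark (assumption): the C8 methyl centre is flattened in step 8, so its configuration is immaterial; it is drawn (R), and if the ligand in step 2 delivers the other sense, compounds 6–14 are simply the C8 epimers and nothing else changes.
Remark (names): bicyclic compounds are named as bicyclo[5.3.0]decanes with the C1–C10 numbering of line 1 (not von Baeyer numbering); the SMILES in the compound list are authoritative.

**Step 1**
Reactants: 1 2-bromo-3-methylcyclopent-2-en-1-one; 2 ethylene glycol
Product: 3 6-bromo-7-methyl-1,4-dioxaspiro[4.4]non-6-ene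
Conditions: p-toluenesulfonic acid monohydrate (cat.), benzene, reflux, Dean–Stark
Reagents that add atoms: none
Why: Acid-catalysed ketalisation driven by azeotropic removal of water; the α-bromine holds the double bond in place, as is usual for 2-halocycloalk-2-enones, and the ketal masks C4 and allows the later bromine–lithium exchange.

**Step 2**
Reactants: 4 (E)-but-2-enal (crotonaldehyde); 5 ethynyltri(propan-2-yl)silane
Product: 6 (R)-3-methyl-5-[tri(propan-2-yl)silyl]pent-4-ynal
Conditions: [Rh(OAc)(C2H4)2]2 (2.5 mol %), (S)-DTBM-SEGPHOS (6 mol %), MeOH, 40 °C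
Reagents that add atoms: none
Why: Rhodium-catalysed asymmetric conjugate alkynylation of an enal, in which the bulky silyl group and ligand suppress alkyne dimerisation and the alkynylrhodium species adds to the β-carbon (C8–C9 bond) with ligand control of the C8 centre.

**Step 3**
Reactants: 3 6-bromo-7-methyl-1,4-dioxaspiro[4.4]non-6-ene; 6 (R)-3-methyl-5-[tri(propan-2-yl)silyl]pent-4-ynal
Product: 8 (3R)-3-methyl-1-(7-methyl-1,4-dioxaspiro[4.4]non-6-en-6-yl)-5-[tri(propan-2-yl)silyl]pent-4-yn-1-ol as both carbinol epimers, via vinyllithium 7 (not isolated)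
Conditions: n-BuLi, THF, −78 °C; then 6, −78 °C; H2O
Reagents that add atoms: none
Why: Bromine–lithium exchange gives the α-keto vinyl anion equivalent 7, which adds 1,2 to the aldehyde and forges C5–C6; the carbinol centre (C6) is formed unselectively on purpose because step 4 removes it.

**Step 4**
Reactants: 8 carbinol epimers
Product: 9 (3R)-3-methyl-1-(7-methyl-1,4-dioxaspiro[4.4]non-6-en-6-yl)-5-[tri(propan-2-yl)silyl]pent-4-yn-1-one
Conditions: Dess–Martin periodinane, pyridine, CH2Cl2, 0 °C → rt
Reagents that add atoms: none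
Why: Dess–Martin oxidation of the allylic alcohol under buffered, non-acidic conditions should spare the labile allylic ketal and the silylalkyne and converges both epimers on one enone.

**Step 5**
Reactants: 9 alkynyl enone
Product: 10 (1S,3R)-3-methyl-1-(7-methyl-1,4-dioxaspiro[4.4]non-6-en-6-yl)-5-[tri(propan-2-yl)silyl]pent-4-yn-1-ol
Conditions: (R)-Me-CBS oxazaborolidine [(R)-1-methyl-3,3-diphenyltetrahydro-1H,3H-pyrrolo[1,2-c][1,3,2]oxazaborole] (0.3 equiv), BH3·SMe2, THF, −30 °C; MeOH
Reagents that add atoms: none
Why: CBS reduction, in which the fully substituted cyclopentenyl group is the large and the CH2 chain the small substituent, so the (R)-catalyst should deliver hydride to give the (S)-carbinol at C6, while the silyl-capped internal alkyne is not hydroborated at this temperature.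

**Step 6**
Reactants: 10 silylated (S)-carbinol
Product: 11 (1S,3R)-3-methyl-1-(7-methyl-1,4-dioxaspiro[4.4]non-6-en-6-yl)pent-4-yn-1-ol
Conditions: Bu4NF, THF, 0 °C → rt
Reagents that add atoms: none
Why: Fluoride-mediated protodesilylation of the alkynylsilane frees the terminal alkyne needed for the alkoxide addition without touching the carbinol or the ketal.

**Step 7**
Reactants: 11 (1S,3R)-alkynyl carbinol
Product: 14 (1R,8R)-4,4-ethylenedioxy-1,8-dimethylbicyclo[5.3.0]dec-5-en-9-one, via lithium alkoxide 12 (not isolated), via methylideneoxolane 13 (not isolated)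
Conditions: MeLi (10 mol %), phenetole, 200 °C (microwave), 1 h
Reagents that add atoms: none
Why: Catalytic MeLi gives lithium alkoxide 12, whose oxygen adds to the internal alkyne carbon C9 in a 5-exo-dig closure to the 2-methylideneoxolane 13, the vinyl anion being protonated by further 11 so that the base turns over. The allyl vinyl ether C10=C9–O–C6–C5=C1 of 13 then undergoes a Claisen [3,3] shift through a boat-like oxabicyclo[3.2.1] transition state that makes C1–C10 and breaks C6–O, so the oxolane is expanded by two carbons to the seven-membered ring with a C9 ketone and a C5=C6 alkene. The closest known reaction type is the base-catalysed tandem 5-exo-dig cyclisation/Claisen rearrangement of 1-alkenyl-4-pentyn-1-ols to ring-fused cyclohept-4-enones. The new quaternary C1 is controlled by the C6 carbinol alone: the tether forces the C5=C6 alkene to be cis within the ring, so the C6–O bond of (6S)-11 stands over one face of the cyclopentene and C10 is delivered suprafacially to that same face of C1, giving (1R)-14, which is the C1 configuration of the target. The step needs 5-exo rather than 6-endo attack (normal for an alkoxide on a terminal alkyne) and rearrangement before the exocyclic enol ether can isomerise into the ring, which the aprotic, acid-free medium and the high temperature should secure; C8 may epimerise next to the ketone, which is irrelevant.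

**Step 8**
Reactants: 14 ketal ketone
Product: 16 (1R)-4,4-ethylenedioxy-1,8-dimethylbicyclo[5.3.0]deca-5,8-dien-9-yl trifluoromethanesulfonate, via lithium enolate 15 (not isolated)
Conditions: LiN(SiMe3)2 (0.95 equiv), THF, −78 °C → rt, 2 h; PhNTf2, 0 °C → rt
Reagents that add atoms: N-phenylbis(trifluoromethanesulfonimide), FC(F)(F)S(=O)(=O)N(c1ccccc1)S(=O)(=O)C(F)(F)F
Why: Thermodynamic enol triflate formation: proton-transfer equilibration of the lithium enolate (slight deficit of a weak amide base at ambient temperature) should favour the tetrasubstituted C8=C9 enolate 15 over the C9=C10 isomer whose sp2 carbon would abut quaternary C1, and O-triflation fixes this regiochemistry, erases the C8 centre and masks C9 as a borane-inert group.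

**Step 9**
Reactants: 16 dienyl triflate
Product: 18 (1R,5S,6S)-4,4-ethylenedioxy-6-hydroxy-1,8-dimethylbicyclo[5.3.0]dec-8-en-9-yl trifluoromethanesulfonate (5α-H; 6α-OH), via alkylborane 17 (not isolated)
Conditions: BH3·THF, THF, 0 °C → rt; NaBO3·4H2O, H2O, rt
Reagents that add atoms: sodium perborate, [Na+].[Na+].O[B-]1(O)OO[B-](O)(O)OO1
Why: Hydroboration–oxidation: BH3 adds cis across the only reactive alkene (the tetrasubstituted, electron-poor enol triflate is inert, whereas a free C8=C9 alkene would compete), boron going to the less substituted C6 from the α face opposite the C1 methyl that leans over the β face of C5, so H-5 and the C6 oxygen (retention in the C–B oxidation) are both α, which sets the trans ring fusion and the C6 carbinol together.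

**Step 10**
Reactants: 18 hydroxy triflate
Product: 19 (1R,5S,6S)-4,4-ethylenedioxy-1,8-dimethylbicyclo[5.3.0]dec-8-en-6-ol
Conditions: Pd(OAc)2 (5 mol %), PPh3, HCO2H, n-Bu3N, DMF, 60 °C
Reagents that add atoms: none
Why: Palladium-catalysed formate reduction of the enol triflate (oxidative addition to zerovalent palladium, formate decarboxylation, C–H reductive elimination) exchanges C9–OTf for C9–H and leaves the trisubstituted C8=C9 alkene exactly where the target needs it, the alcohol and ketal being untouched under amine-buffered conditions.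

**Step 11**
Reactants: 19 hydroxy ketal
Product: 20 (1R,5S,6S)-6-hydroxy-1,8-dimethylbicyclo[5.3.0]dec-8-en-4-one
Conditions: pyridinium p-toluenesulfonate (cat.), acetone/H2O, 50 °C
Reagents that add atoms: water, O
Why: Mild acid-catalysed ketal hydrolysis unveils the C4 ketone, the weak acid being chosen to avoid dehydration of the β-hydroxy ketone and epimerisation at C5.

**Step 12**
Reactants: 20 hydroxy ketone
Product: 21 (1R,4R,5S,6S)-1,8-dimethyl-4-(propan-2-yl)bicyclo[5.3.0]dec-8-ene-4,6-diol
Conditions: CeCl3 (anhydrous), i-PrMgCl (excess), THF, −78 → 0 °C; H2O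
Reagents that add atoms: isopropylmagnesium chloride, CC(C)[Mg]Cl
Why: CeCl3-promoted Grignard (organocerium) addition, which curbs enolisation and β-hydride reduction by the secondary reagent; in the trans-fused bicycle the axial C1 methyl is 1,3 to C4 and shields the β face of the cyclopentanone, so isopropyl should enter from the α face (the side of H-5 and of the C6 alkoxide formed in situ) and the new C4 hydroxyl is β, cis to the methyl. This compound corresponds to the natural daucane diol jaeschkeanadiol.

**Step 13**
Reactants: 21 diol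
Product: 22 (1R,4R,5S,6S)-4-hydroxy-1,8-dimethyl-4-(propan-2-yl)bicyclo[5.3.0]dec-8-en-6-yl 4-methoxybenzoate
Conditions: 4-MeOC6H4COCl, Et3N, 4-(dimethylamino)pyridine, CH2Cl2, rt → 40 °C
Reagents that add atoms: 4-methoxybenzoyl chloride, COc1ccc(cc1)C(Cl)=O
Why: Acylation under nucleophilic catalysis takes the secondary C6 hydroxyl only, the tertiary C4 hydroxyl being inert, and the ester also protects C6 during the oxidation of step 14.

**Step 14**
Reactants: 22 anisoate
Product: 23 (1S,4R,5S,6S)-4-hydroxy-1,8-dimethyl-10-oxo-4-(propan-2-yl)bicyclo[5.3.0]dec-8-en-6-yl 4-methoxybenzoate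
Conditions: CrO3, 3,5-dimethylpyrazole, CH2Cl2, −20 °C
Reagents that add atoms: chromium trioxide, O=[Cr](=O)=O
Why: Allylic oxidation with the CrO3–3,5-dimethylpyrazole complex: trisubstituted cycloalkenes are oxidised to enones at the ring CH2 bonded to the CH terminus of the alkene (as in the conversion of Δ5-steroids into 7-ketones), here C10, whereas C7 hangs on the substituted terminus and is deactivated by the neighbouring acyloxy group, and a transposed C8 tertiary chromate would collapse to the same enone.

**Step 15**
Reactants: 23 enone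
Product: 24 (1S,4R,5S,6S,10S)-4,10-dihydroxy-1,8-dimethyl-4-(propan-2-yl)bicyclo[5.3.0]dec-8-en-6-yl 4-methoxybenzoate
Conditions: NaBH4, CeCl3·7H2O, MeOH, −78 → 0 °C
Reagents that add atoms: none
Why: Luche reduction gives 1,2-reduction of the enone; with the ring fusion now trans the C1 methyl is axial and stands over the β face of the C10 carbonyl, so hydride should arrive from the α face and the hydroxyl ends β (10S), cis to the methyl, the same sense as in borohydride reductions of decalones flanked by an angular methyl group.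

**Step 16**
Reactants: 24 allylic alcohol
Product: 25 (1S,4R,5S,6S,10S)-10-acetoxy-4-hydroxy-1,8-dimethyl-4-(propan-2-yl)bicyclo[5.3.0]dec-8-en-6-yl 4-methoxybenzoate (CNP0256979.3)
Conditions: Ac2O, pyridine, 4-(dimethylamino)pyridine (cat.), CH2Cl2, rt
Reagents that add atoms: acetic anhydride, CC(=O)OC(C)=O
Why: Catalysed acetylation of the secondary allylic alcohol, the hindered tertiary C4 hydroxyl not being acylated at room temperature, so the target should result without further protecting-group steps.

**Compound list**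

1 | 2-bromo-3-methylcyclopent-2-en-1-one | CC1=C(Br)C(=O)CC1 | starting material
2 | ethylene glycol | OCCO | starting material
3 | 6-bromo-7-methyl-1,4-dioxaspiro[4.4]non-6-ene | CC1=C(Br)C2(CC1)OCCO2 | intermediate
4 | (E)-but-2-enal | C/C=C/C=O | starting material
5 | ethynyltri(propan-2-yl)silane | C#C[Si](C(C)C)(C(C)C)C(C)C | starting material
6 | (R)-3-methyl-5-[tri(propan-2-yl)silyl]pent-4-ynal | CC(C)[Si](C(C)C)(C(C)C)C#C[C@H](C)CC=O | intermediate
7 | (7-methyl-1,4-dioxaspiro[4.4]non-6-en-6-yl)lithium | CC1=C([Li])C2(CC1)OCCO2 | intermediate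
8 | (3R)-3-methyl-1-(7-methyl-1,4-dioxaspiro[4.4]non-6-en-6-yl)-5-[tri(propan-2-yl)silyl]pent-4-yn-1-ol, both carbinol epimers | CC(C)[Si](C(C)C)(C(C)C)C#C[C@H](C)CC(O)C1=C(C)CCC12OCCO2 | intermediate
9 | (3R)-3-methyl-1-(7-methyl-1,4-dioxaspiro[4.4]non-6-en-6-yl)-5-[tri(propan-2-yl)silyl]pent-4-yn-1-one | CC(C)[Si](C(C)C)(C(C)C)C#C[C@H](C)CC(=O)C1=C(C)CCC12OCCO2 | intermediate
10 | (1S,3R)-3-methyl-1-(7-methyl-1,4-dioxaspiro[4.4]non-6-en-6-yl)-5-[tri(propan-2-yl)silyl]pent-4-yn-1-ol | CC(C)[Si](C(C)C)(C(C)C)C#C[C@H](C)C[C@H](O)C1=C(C)CCC12OCCO2 | intermediate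
11 | (1S,3R)-3-methyl-1-(7-methyl-1,4-dioxaspiro[4.4]non-6-en-6-yl)pent-4-yn-1-ol (key-step precursor) | C#C[C@H](C)C[C@H](O)C1=C(C)CCC12OCCO2 | intermediate
12 | lithium alkoxide of 11 | C#C[C@H](C)C[C@H](O[Li])C1=C(C)CCC12OCCO2 | intermediate
13 | (3R,5S)-3-methyl-2-methylidene-5-(7-methyl-1,4-dioxaspiro[4.4]non-6-en-6-yl)oxolane | C=C1[C@H](C)C[C@H](O1)C2=C(C)CCC23OCCO3 | intermediate
14 | (1R,8R)-4,4-ethylenedioxy-1,8-dimethylbicyclo[5.3.0]dec-5-en-9-one (key-step product) | O=C1C[C@@]2(C)CCC3(OCCO3)C2=CC[C@H]1C | intermediate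
15 | lithium C8=C9 enolate of 14 | CC1=C(O[Li])C[C@@]2(C)CCC3(OCCO3)C2=CC1 | intermediate
16 | (1R)-4,4-ethylenedioxy-1,8-dimethylbicyclo[5.3.0]deca-5,8-dien-9-yl trifluoromethanesulfonate | CC1=C(OS(=O)(=O)C(F)(F)F)C[C@@]2(C)CCC3(OCCO3)C2=CC1 | intermediate
17 | 6α-boryl-5α-H adduct of 16 (alkylborane) | B[C@H]1CC(C)=C(OS(=O)(=O)C(F)(F)F)C[C@@]2(C)CCC3(OCCO3)[C@H]12 | intermediate
18 | (1R,5S,6S)-4,4-ethylenedioxy-6-hydroxy-1,8-dimethylbicyclo[5.3.0]dec-8-en-9-yl trifluoromethanesulfonate | O[C@H]1CC(C)=C(OS(=O)(=O)C(F)(F)F)C[C@@]2(C)CCC3(OCCO3)[C@H]12 | intermediate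
19 | (1R,5S,6S)-4,4-ethylenedioxy-1,8-dimethylbicyclo[5.3.0]dec-8-en-6-ol | O[C@H]1CC(C)=CC[C@@]2(C)CCC3(OCCO3)[C@H]12 | intermediate
20 | (1R,5S,6S)-6-hydroxy-1,8-dimethylbicyclo[5.3.0]dec-8-en-4-one | O[C@H]1CC(C)=CC[C@@]2(C)CCC(=O)[C@H]12 | intermediate
21 | (1R,4R,5S,6S)-1,8-dimethyl-4-(propan-2-yl)bicyclo[5.3.0]dec-8-ene-4,6-diol | O[C@H]1CC(C)=CC[C@@]2(C)CC[C@@](O)(C(C)C)[C@H]12 | intermediate
22 | (1R,4R,5S,6S)-4-hydroxy-1,8-dimethyl-4-(propan-2-yl)bicyclo[5.3.0]dec-8-en-6-yl 4-methoxybenzoate | COc1ccc(cc1)C(=O)O[C@H]2CC(C)=CC[C@@]3(C)CC[C@@](O)(C(C)C)[C@H]23 | intermediate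
23 | (1S,4R,5S,6S)-4-hydroxy-1,8-dimethyl-10-oxo-4-(propan-2-yl)bicyclo[5.3.0]dec-8-en-6-yl 4-methoxybenzoate | COc1ccc(cc1)C(=O)O[C@H]2CC(C)=CC(=O)[C@@]3(C)CC[C@@](O)(C(C)C)[C@H]23 | intermediate
24 | (1S,4R,5S,6S,10S)-4,10-dihydroxy-1,8-dimethyl-4-(propan-2-yl)bicyclo[5.3.0]dec-8-en-6-yl 4-methoxybenzoate | COc1ccc(cc1)C(=O)O[C@H]2CC(C)=C[C@H](O)[C@@]3(C)CC[C@@](O)(C(C)C)[C@H]23 | intermediate
25 | (1S,4R,5S,6S,10S)-10-acetoxy-4-hydroxy-1,8-dimethyl-4-(propan-2-yl)bicyclo[5.3.0]dec-8-en-6-yl 4-methoxybenzoate (CNP0256979.3) | COc1ccc(C(=O)O[C@H]2CC(C)=C[C@H](OC(C)=O)[C@@]3(C)CC[C@@](O)(C(C)C)[C@H]23)cc1 | target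

**Step count and risks**

Total: 16 steps. Longest linear sequence: 15 steps (steps 1 and 3–16, or equally steps 2 and 3–16).

Steps most likely to fail:

- **Step 9 (hydroboration).** While C5 is sp2, the C1 methyl and the C10 methylene flank it almost symmetrically, so borane may approach from both faces and the facial selectivity that sets the trans ring fusion could be poor. The fallback sets out from 16. The triflate is reduced first (Pd(OAc)2, PPh3, HCO2H, n-Bu3N) to the diene ketal F1. The allylic ketal is hydrolysed (pyridinium p-toluenesulfonate, wet acetone) to the C4 enone F2. Boron is then added to C6 by copper-catalysed conjugate borylation (CuCl, NaOt-Bu, a bisphosphine, bis(pinacolato)diboron, MeOH), the isolated C8=C9 alkene being inert, to give the β-boryl ketone F3. Oxidation with NaBO3·4H2O returns to the route at 20. In this variant C6 is set in the boryl–copper addition to a planar enone and C5 in a separate protonation, so each centre can be tuned on its own.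

- **Step 14 (allylic oxidation).** Hydrogen abstraction may begin at C7 or at the C8 methyl, or stall at the neopentyl C10, so the regioselectivity of the oxidation could be poor. The fallback sets out from 22. The only alkene is epoxidised (mCPBA, NaHCO3) to the 8,9-epoxide F4. The epoxide is opened at the secondary C9 with PhSeNa (from PhSeSePh and NaBH4, EtOH) to the hydroxy selenide F5. Oxidation with H2O2 makes the selenoxide eliminate toward C10, the only side with a hydrogen, giving the tertiary allylic alcohol F6. A Babler–Dauben oxidative transposition with [C5H5NH][CrO3Cl] then returns to the route at 23. The C8 and C9 configurations in F4–F6 are immaterial.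

- **Step 12 (isopropyl addition).** The secondary Grignard reagent may enolise the ketone toward C5 or reduce it by β-hydride transfer, and the β-alkoxide may open by retro-aldol cleavage, instead of clean addition. The fallback sets out from 20. The sp2, hydride-free nucleophile isopropenylmagnesium bromide is added with CeCl3 to give the isopropenyl carbinol F7. The 1,1-disubstituted alkene is then hydrogenated selectively (H2, RhCl(PPh3)3, benzene), which returns to the route at 21.

**Further compounds**

F1 | step 9 | (1R)-4,4-ethylenedioxy-1,8-dimethylbicyclo[5.3.0]deca-5,8-diene | CC1=CC[C@@]2(C)CCC3(OCCO3)C2=CC1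
F2 | step 9 | (1R)-1,8-dimethylbicyclo[5.3.0]deca-5,8-dien-4-one | CC1=CC[C@@]2(C)CCC(=O)C2=CC1
F3 | step 9 | 6α-(pinacolatoboryl)-5α-H-1,8-dimethylbicyclo[5.3.0]dec-8-en-4-one | CC1(C)OB(OC1(C)C)[C@H]2CC(C)=CC[C@@]3(C)CCC(=O)[C@H]23
F4 | step 14 | 8,9-epoxide of 22 | COc1ccc(cc1)C(=O)O[C@H]2CC3(C)OC3C[C@@]4(C)CC[C@@](O)(C(C)C)[C@H]24
F5 | step 14 | 8-hydroxy-9-(phenylselanyl) derivative of 22 | COc1ccc(cc1)C(=O)O[C@H]2CC(C)(O)C([Se]c3ccccc3)C[C@@]4(C)CC[C@@](O)(C(C)C)[C@H]24
F6 | step 14 | 8-hydroxy-Δ9(10) tertiary allylic alcohol | COc1ccc(cc1)C(=O)O[C@H]2CC(C)(O)C=C[C@@]3(C)CC[C@@](O)(C(C)C)[C@H]23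
F7 | step 12 | (1R,4S,5S,6S)-1,8-dimethyl-4-(prop-1-en-2-yl)bicyclo[5.3.0]dec-8-ene-4,6-diol | O[C@H]1CC(C)=CC[C@@]2(C)CC[C@@](O)(C(C)=C)[C@H]12
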